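## Retrosynthetic overview

1. The hydroxy-methoxy-quinone comes from a 2,3,5,6-tetramethoxyaryl group (CAN oxidation, then selective hydrolysis). The CH2–aryl bond comes from a Ni-catalysed coupling of a neopentyl decalin iodide with the tetramethoxyaryl Grignard reagent.
2. The C1 and C2 stereocentres come from conjugate methylation and enolate methylation of a cis-fused decalin enoate.
3. The cis ring fusion (C8a–H) comes from an allylic diazene transposition of an enone tosylhydrazone.
4. The bicyclic enedione ester comes from a Michael addition of 2-methylcyclohexane-1,3-dione to the Nazarov reagent, then a new phosphoric-acid-catalysed desymmetrising aldol condensation that sets C4a.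
5. Ring order: ring A is bought (cyclohexane-1,3-dione), ring B is closed by the annulation, and the arene is built separately from hydroquinone and joined last.

**Assumption:** the SMILES is read as the (1R,2R,4aR,8aS) isomer, a cis-decalin with the angular CH3, the ring-fusion H, the C2 methyl and the CH2–quinone arm on one face and the C1 methyl on the other. Locants follow naphthalene numbering: C1 = quaternary carbon bearing the CH2–quinone arm, C2 = CH–CH3, C4a = angular-methyl carbon, C5 = methylidene carbon, C8a = ring-fusion CH.

## Route

**Step 1**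
Reactants: 1 cyclohexane-1,3-dione
Product: 2 2-methylcyclohexane-1,3-dione
Conditions: MeI, KOH, H2O/MeOH, 65 °C; then HCl
Reagents that add atoms: iodomethane, CI
Why: Classical C-alkylation of the stabilised 1,3-dione enolate; no stereocentre is formed.

**Step 2**
Reactants: 3 methyl acetate; 4 acrolein
Product: 5 methyl 3-hydroxypent-4-enoate (racemic)
Conditions: LDA, THF, −78 °C; then 4, −78 °C; aq NH4Cl
Reagents that add atoms: none
Why: Aldol addition of the lithium ester enolate to the aldehyde (clean 1,2-addition at −78 °C); the carbinol centre is removed in the next step, so its configuration does not matter.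

**Step 3**
Reactants: 5 methyl 3-hydroxypent-4-enoate
Product: 6 methyl 3-oxopent-4-enoate (Nazarov reagent)
Conditions: Jones reagent (CrO3, H2SO4), acetone, 0–5 °C; kept cold with BHT and used promptly
Reagents that add atoms: none
Why: Jones oxidation of the secondary allylic alcohol to the vinyl ketone.

**Step 4**
Reactants: 2 2-methylcyclohexane-1,3-dione; 6 methyl 3-oxopent-4-enoate
Product: 7 methyl 5-(1-methyl-2,6-dioxocyclohexyl)-3-oxopentanoate (achiral)
Conditions: 6 (1.3 equiv), Et3N (2 mol%), MeCN, 0→23 °C; AcOH quench, short silica plug
Reagents that add atoms: none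
Why: Michael addition in which the much more acidic cyclic 1,3-dione, not the β-keto ester, is the donor under catalytic amine; the new quaternary carbon carries two identical ring arms and is not yet stereogenic.

**Step 5**
Reactants: 7 methyl 5-(1-methyl-2,6-dioxocyclohexyl)-3-oxopentanoate
Product: 8 methyl (4aR)-4a-methyl-2,5-dioxo-2,3,4,4a,5,6,7,8-octahydronaphthalene-1-carboxylate
Conditions: TRIP (5 mol%, single enantiomer of the sense that gives 4aR), toluene, 5 Å MS, 50 °C
Reagents that add atoms: none
Why: Proposed new method: a chiral-phosphoric-acid-catalysed desymmetrising intramolecular aldol condensation (the ring-closing half of a Robinson annulation) in which the acid binds the β-keto-ester enol through P=O and one of the two enantiotopic ring carbonyls through P–OH in a chair-like bifunctional transition state, so that C–C bond formation at one carbonyl fixes the angular quaternary centre as 4aR before dehydration (the matched catalyst enantiomer is chosen by trial); the closest known chemistry is the Hajos–Parrish–Eder–Sauer–Wiechert reaction and the phosphoric-acid desymmetrisation of 2-methyl-2-(3-oxobutyl)-1,3-diones to Wieland–Miescher ketone, neither shown with a β-keto-ester donor of this kind.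

**Step 6**
Reactants: 8
Product: 9 methyl (4aS)-4a-methyl-5-methylidene-2-oxo-2,3,4,4a,5,6,7,8-octahydronaphthalene-1-carboxylate (descriptor changes by CIP priority only)
Conditions: Ph3PCH3Br (2.5 equiv), KHMDS (2.4 equiv), THF, 0→60 °C; AcOH; then DBU (cat.), CH2Cl2 to re-conjugate
Reagents that add atoms: methyltriphenylphosphonium bromide (ylide precursor), C[P+](c1ccccc1)(c1ccccc1)c1ccccc1.[Br-]
Why: Wittig methylenation; the first equivalent of ylide turns the vinylogous β-keto ester into its unreactive dienolate, so only the saturated C5 ketone is olefinated.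

**Step 7**
Reactants: 9
Product: 10 methyl (4aS)-4a-methyl-5-methylidene-2-(2-tosylhydrazinylidene)-2,3,4,4a,5,6,7,8-octahydronaphthalene-1-carboxylate
Conditions: TsNHNH2 (1.2 equiv), PPTS (5 mol%), EtOH, 50 °C
Reagents that add atoms: p-toluenesulfonyl hydrazide, Cc1ccc(cc1)S(=O)(=O)NN
Why: Tosylhydrazone condensation at the only remaining ketone (C2).

**Step 8**
Reactants: 10
Product: 11 methyl (4aR,8aR)-4a-methyl-5-methylidene-3,4,4a,5,6,7,8,8a-octahydronaphthalene-1-carboxylate
Conditions: catecholborane (2 equiv), CHCl3, 0 °C; then NaOAc·3H2O, 60 °C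
Reagents that add atoms: none
Why: Kabalka reduction with allylic diazene rearrangement: hydride adds to C2=N anti to the angular methyl, and the diazene then delivers H suprafacially to C8a on the face syn to the angular methyl with loss of N2, giving the cis ring fusion and moving the alkene into conjugation with the ester (the same course as cholest-4-en-3-one → 5β-cholest-3-ene).

**Step 9**
Reactants: 11
Product: 12 methyl (1R,2R,4aR,8aR)-1,2,4a-trimethyl-5-methylidenedecahydronaphthalene-1-carboxylate
Conditions: Me2CuLi (3 equiv), TMSCl, THF, −78→−20 °C; then MeLi, −78→0 °C; MeI, DMPU, −78→0 °C (one pot)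
Reagents that add atoms: lithium dimethylcuprate, [Li+].C[Cu-]C; iodomethane, CI
Why: Cuprate conjugate addition followed by enolate alkylation: methyl adds to C2 on the convex face of the cis-decalin (the face of H-8a and the angular methyl, away from ring A), and MeI then attacks the exocyclic ester enolate anti to the new pseudoaxial C2 methyl (A1,3-strain control), so the two new methyls are trans and the ester ends syn to C2–CH3, H-8a and C4a–CH3.

**Step 10**
Reactants: 12
Product: 13 [(1R,2R,4aR,8aR)-1,2,4a-trimethyl-5-methylidenedecahydronaphthalen-1-yl]methanol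
Conditions: LiAlH4, THF, 0→66 °C
Reagents that add atoms: none
Why: Hydride reduction of the hindered ester to the neopentyl alcohol; no stereocentre is affected.

**Step 11**
Reactants: 13
Product: 14 (1R,2R,4aR,8aR)-1-(iodomethyl)-1,2,4a-trimethyl-5-methylidenedecahydronaphthalene
Conditions: I2, PPh3, imidazole, toluene, 90 °C
Reagents that add atoms: iodine, II
Why: Garegg–Samuelsson (Appel-type) iodination through the alkoxyphosphonium salt; SN2 at the primary carbon avoids neopentyl rearrangement and imidazole buffers the acid so the exocyclic alkene stays in place.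

**Step 12**
Reactants: 15 hydroquinone
Product: 16 2,5-dihydroxy-1,4-benzoquinone
Conditions: 30% H2O2, 50% aq NaOH, 40 °C; then HCl
Reagents that add atoms: hydrogen peroxide, OO
Why: Known alkaline peroxide oxidation of hydroquinone, which hydroxylates the quinone twice by conjugate addition and re-oxidation.

**Step 13**
Reactants: 16
Product: 17 2,5-dimethoxy-1,4-benzoquinone
Conditions: MeOH, conc. H2SO4 (cat.), 23 °C
Reagents that add atoms: methanol, CO
Why: Acid-catalysed vinylogous Fischer esterification of the two vinylogous acid OH groups.

**Step 14**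
Reactants: 17
Product: 18 2,5-dimethoxybenzene-1,4-diol
Conditions: Na2S2O4, EtOAc/H2O, 23 °C
Reagents that add atoms: none
Why: Dithionite reduction of the quinone to the hydroquinone.

**Step 15**
Reactants: 18
Product: 19 1,2,4,5-tetramethoxybenzene
Conditions: Me2SO4, K2CO3, acetone, 56 °C, under N2
Reagents that add atoms: dimethyl sulfate, COS(=O)(=O)OC
Why: Williamson O-methylation of both phenols.

**Step 16**
Reactants: 19
Product: 20 3-bromo-1,2,4,5-tetramethoxybenzene
Conditions: NBS (1.0 equiv), MeCN, 0→23 °C
Reagents that add atoms: N-bromosuccinimide, BrN1C(=O)CCC1=O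
Why: Electrophilic aromatic bromination; the two ring C–H positions are equivalent and one equivalent of NBS gives the monobromide.

**Step 17**
Reactants: 20
Product: 21 (2,3,5,6-tetramethoxyphenyl)magnesium bromide (THF solution, titrated and used directly)
Conditions: Mg turnings (activated with 1,2-dibromoethane), LiCl, THF, 50 °C
Reagents that add atoms: magnesium, [Mg]
Why: Grignard formation by oxidative insertion of Mg into the aryl C–Br bond; LiCl speeds insertion into the electron-rich, di-ortho-substituted bromide and keeps the reagent soluble.

**Step 18**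
Reactants: 14; 21 (3 equiv)
Product: 22 3-{[(1R,2R,4aR,8aS)-1,2,4a-trimethyl-5-methylidenedecahydronaphthalen-1-yl]methyl}-1,2,4,5-tetramethoxybenzene
Conditions: NiCl2(dppf) (10 mol%), THF/Et2O, 45 °C
Reagents that add atoms: none
Why: Nickel-catalysed Kumada coupling of a neopentyl iodide with an aryl Grignard reagent, a known reaction class with NiCl2(dppf): Ni activates the primary C–I bond through a neopentyl radical, the quaternary C1 leaves no β-hydrogen, the radical cannot reach the C5 methylidene because the CH2 arm and C5 are trans across ring B, and reductive elimination forms the CH2–aryl bond without touching any stereocentre.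

**Step 19**
Reactants: 22
Product: 23 2,5-dimethoxy-3-{[(1R,2R,4aR,8aS)-1,2,4a-trimethyl-5-methylidenedecahydronaphthalen-1-yl]methyl}cyclohexa-2,5-diene-1,4-dione
Conditions: (NH4)2Ce(NO3)6 (2.5 equiv), MeCN/H2O 2:1, 0 °C
Reagents that add atoms: water, O
Why: CAN oxidative demethylation of a para-dimethoxy pair to the p-quinone; the two para pairs are symmetry-equivalent so one quinone results, and the exocyclic alkene survives at 0 °C.

**Step 20**
Reactants: 23
Product: 24 2-hydroxy-5-methoxy-3-{[(1R,2R,4aR,8aS)-1,2,4a-trimethyl-5-methylidenedecahydronaphthalen-1-yl]methyl}cyclohexa-2,5-diene-1,4-dione (target, CID71726091)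
Conditions: 2 M aq KOH, MeOH, 23 °C; then 1 M HCl
Reagents that add atoms: potassium hydroxide, [K+].[OH-]
Why: Addition–elimination hydrolysis of the vinylogous ester next to the alkyl group, whose methoxy is twisted out of conjugation by the side chain and is the more labile one (the selectivity precedented for ilimaquinone-type 3-alkyl-2,5-dimethoxyquinones); the basic conditions leave the exocyclic alkene in place.

## Compound list

1 | cyclohexane-1,3-dione | O=C1CCCC(=O)C1 | starting material
2 | 2-methylcyclohexane-1,3-dione | CC1C(=O)CCCC1=O | intermediate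
3 | methyl acetate | COC(C)=O | starting material
4 | acrolein | C=CC=O | starting material
5 | methyl 3-hydroxypent-4-enoate (racemic) | C=CC(O)CC(=O)OC | intermediate
6 | methyl 3-oxopent-4-enoate | C=CC(=O)CC(=O)OC | intermediate
7 | methyl 5-(1-methyl-2,6-dioxocyclohexyl)-3-oxopentanoate | COC(=O)CC(=O)CCC1(C)C(=O)CCCC1=O | intermediate
8 | methyl (4aR)-4a-methyl-2,5-dioxo-2,3,4,4a,5,6,7,8-octahydronaphthalene-1-carboxylate | O=C1CCCC2=C(C(=O)OC)C(=O)CC[C@@]12C | intermediate
9 | methyl (4aS)-4a-methyl-5-methylidene-2-oxo-2,3,4,4a,5,6,7,8-octahydronaphthalene-1-carboxylate | C=C1CCCC2=C(C(=O)OC)C(=O)CC[C@@]12C | intermediate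
10 | methyl (4aS)-4a-methyl-5-methylidene-2-(2-tosylhydrazinylidene)-2,3,4,4a,5,6,7,8-octahydronaphthalene-1-carboxylate | C=C1CCCC2=C(C(=O)OC)C(=NNS(=O)(=O)c3ccc(C)cc3)CC[C@@]12C | intermediate
11 | methyl (4aR,8aR)-4a-methyl-5-methylidene-3,4,4a,5,6,7,8,8a-octahydronaphthalene-1-carboxylate | C=C1CCC[C@H]2C(C(=O)OC)=CCC[C@@]12C | intermediate
12 | methyl (1R,2R,4aR,8aR)-1,2,4a-trimethyl-5-methylidenedecahydronaphthalene-1-carboxylate | C=C1CCC[C@H]2[C@](C)(C(=O)OC)[C@H](C)CC[C@@]12C | intermediate
13 | [(1R,2R,4aR,8aR)-1,2,4a-trimethyl-5-methylidenedecahydronaphthalen-1-yl]methanol | C=C1CCC[C@H]2[C@](C)(CO)[C@H](C)CC[C@@]12C | intermediate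
14 | (1R,2R,4aR,8aR)-1-(iodomethyl)-1,2,4a-trimethyl-5-methylidenedecahydronaphthalene | C=C1CCC[C@H]2[C@](C)(CI)[C@H](C)CC[C@@]12C | intermediate
15 | hydroquinone | Oc1ccc(O)cc1 | starting material
16 | 2,5-dihydroxy-1,4-benzoquinone | O=C1C=C(O)C(=O)C=C1O | intermediate
17 | 2,5-dimethoxy-1,4-benzoquinone | COC1=CC(=O)C(OC)=CC1=O | intermediate
18 | 2,5-dimethoxybenzene-1,4-diol | COc1cc(O)c(OC)cc1O | intermediate
19 | 1,2,4,5-tetramethoxybenzene | COc1cc(OC)c(OC)cc1OC | intermediate
20 | 3-bromo-1,2,4,5-tetramethoxybenzene | COc1cc(OC)c(OC)c(Br)c1OC | intermediate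
21 | (2,3,5,6-tetramethoxyphenyl)magnesium bromide | COc1cc(OC)c(OC)c([Mg]Br)c1OC | intermediate
22 | 3-{[(1R,2R,4aR,8aS)-1,2,4a-trimethyl-5-methylidenedecahydronaphthalen-1-yl]methyl}-1,2,4,5-tetramethoxybenzene | C=C1CCC[C@H]2[C@](C)(Cc3c(OC)c(OC)cc(OC)c3OC)[C@H](C)CC[C@@]12C | intermediate
23 | 2,5-dimethoxy-3-{[(1R,2R,4aR,8aS)-1,2,4a-trimethyl-5-methylidenedecahydronaphthalen-1-yl]methyl}-1,4-benzoquinone | C=C1CCC[C@H]2[C@](C)(CC3=C(OC)C(=O)C=C(OC)C3=O)[C@H](C)CC[C@@]12C | intermediate
24 | 2-hydroxy-5-methoxy-3-{[(1R,2R,4aR,8aS)-1,2,4a-trimethyl-5-methylidenedecahydronaphthalen-1-yl]methyl}-1,4-benzoquinone | C=C1CCC[C@H]2[C@](C)(CC3=C(O)C(=O)C=C(OC)C3=O)[C@H](C)CC[C@@]12C | target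

## Step count

- Total steps: 20.
- Longest linear sequence: 13 steps (steps 2–11, then 18–20, from methyl acetate and acrolein). That is 13/20 = 0.65 of the total. The dione branch (step 1) joins at step 4, and the six-step arene branch (steps 12–17) joins at step 18.

## Three steps most likely to fail

1. **Step 5 (proposed new asymmetric aldol condensation).** The risk is low enantioselectivity or a racemic background cyclisation of the acidic β-keto ester. Fallback with known chemistry: make (R)-Wieland–Miescher ketone from 2 and methyl vinyl ketone by the D-proline Hajos–Parrish–Eder–Sauer–Wiechert annulation, then install the C1 ester by α-iodination of the enone (I2, pyridine) and Pd-catalysed methoxycarbonylation (CO, MeOH) to reach 8.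
2. **Step 9 (conjugate methylation / enolate methylation setting C2 and C1).** The risks are a sluggish addition to the enoate and MeI entering the cis-decalin enolate on the wrong face. Fallback: swap the roles of the two C1 substituents. Alkylate the same enolate with 2,3,5,6-tetramethoxybenzyl bromide (from 19 by Rieche formylation, NaBH4, PBr3) so that the arylmethyl arm enters on the face MeI preferred, then reduce the ester to the C1 methyl (LiAlH4; MsCl; LiEt3BH). This gives 22 directly and replaces steps 10, 11, 17 and 18.
3. **Step 18 (Ni-catalysed neopentyl–aryl coupling with a di-ortho-substituted Grignard).** The risks are slow coupling, reduction of the iodide or biaryl formation. Fallback: oxidise 13 to the aldehyde, add 3-lithio-1,2,4,5-tetramethoxybenzene (n-BuLi on 19) and remove the benzylic hydroxyl by Barton–McCombie deoxygenation to give 22.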